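The cyclohexene ring (C1 aroyl-bearing, C2 prenyl-bearing, C3=C4 alkene with methyl on C3, C6 phenyl-bearing) is cut into two three-carbon pieces. Because C1 lies α to the exocyclic carbonyl carbon and C3 is an alkene carbon two atoms away, C1–C2–C3 maps onto a vinylogous ester-stabilised phosphorus ylide, and C4–C5–C6 onto cinnamaldehyde. Under iminium catalysis, conjugate addition forms C1–C6 and sets the phenyl-bearing stereocenter; intramolecular Wittig olefination then forms C3=C4, giving a 6-phenylcyclohexa-1,3-diene ester in one operation. Later the ester becomes the benzofuranyl ketone, the prenyl group reaches C2 by Grignard addition and anionic oxy-Cope shift, and a chelation-controlled demethylation ends the route.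

Key step: step 3

Remark: the cyclohexene ring atoms are numbered C1 (aroyl-bearing) to C6 (phenyl-bearing) throughout. The target is the (1R,2S,6R) isomer, with the aroyl group cis to the prenyl group and trans to the phenyl group. The two enoate/enal partners, 3,5-dimethoxyphenol, 2-bromo-1,1-diethoxyethane and prenylmagnesium chloride solution are taken as commercial.

Step 1
Reactants: 1 ethyl (2E)-pent-2-enoate
Product: 2 ethyl (2E)-4-bromopent-2-enoate (racemic)
Conditions: NBS, AIBN (cat.), PhCF3, 85 °C
Reagents that add atoms: N-bromosuccinimide, O=C1CCC(=O)N1Br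
Why: Wohl–Ziegler radical bromination should take the allylic γ-position, the only activated C–H site, and leave the conjugated E-enoate in place; the new stereocenter is racemic and is destroyed in step 3.

Step 2
Reactants: 2 ethyl (2E)-4-bromopent-2-enoate
Product: 3 [(3E)-5-ethoxy-5-oxopent-3-en-2-yl]triphenylphosphonium bromide (racemic)
Conditions: PPh3, MeCN, 70 °C
Reagents that add atoms: triphenylphosphine, c1ccc(cc1)P(c1ccccc1)c1ccccc1
Why: SN2 displacement of the allylic bromide by PPh3 (quaternisation) should give the phosphonium salt, whose conjugated ester makes the P–CH proton acidic enough for a carbonate base.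

Step 3
Reactants: 3 [(3E)-5-ethoxy-5-oxopent-3-en-2-yl]triphenylphosphonium bromide; 4 (2E)-3-phenylprop-2-enal (cinnamaldehyde)
Product: 7 ethyl (6S)-3-methyl-6-phenylcyclohexa-1,3-diene-1-carboxylate, via phosphorus ylide 5 (not isolated), via Michael adduct 6 (not isolated)
Conditions: (S)-2-[diphenyl(trimethylsilyloxy)methyl]pyrrolidine (20 mol%), K2CO3, CHCl3, 0 °C to rt
Reagents that add atoms: none
Why: K2CO3 converts 3 into the vinylogous ylide 5, whose negative charge is shared between the phosphorus-bearing carbon and the ester α-carbon, while the secondary amine turns 4 into an iminium ion; the ester α-carbon of 5 adds to the β-carbon of that ion (Michael addition, C1–C6 bond) and proton transfer returns the ylide as 6. The ylide carbon of 6 then attacks the aldehyde carbon and the oxaphosphetane collapses (intramolecular Wittig olefination), which closes the six-membered ring as a 6-exo-trig carbonyl addition and forms the C3=C4 double bond. The closest known reaction type is the amine-catalysed asymmetric tandem Michael addition/ylide olefination of enals with crotonate-derived phosphorus ylides to cyclohexa-1,3-dienes. The only stereocenter, C6, is set by the catalyst: the diphenyl(silyloxy)methyl group shields one face of the E-configured iminium ion, so the ylide should add from the open face and give the 6S diene. The step needs conjugate addition through the ester α-carbon in preference to direct olefination of the aldehyde; iminium activation of the β-carbon and the crowding at the methyl- and PPh3-bearing ylide carbon should secure it. Ring closure is regiospecific because only the phosphorus-bearing carbon can olefinate.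

Step 4
Reactants: 7 ethyl (6S)-3-methyl-6-phenylcyclohexa-1,3-diene-1-carboxylate
Product: 8 (6S)-N-methoxy-N,3-dimethyl-6-phenylcyclohexa-1,3-diene-1-carboxamide
Conditions: MeNHOMe·HCl, i-PrMgCl, THF, −20 °C
Reagents that add atoms: N,O-dimethylhydroxylamine hydrochloride, CNOC.Cl
Why: the magnesium amide made from MeNHOMe·HCl and i-PrMgCl should convert the ethyl ester directly into the N-methoxy-N-methylamide (ester aminolysis) without touching the diene or the C6 stereocenter.

Step 5
Reactants: 9 3,5-dimethoxyphenol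
Product: 10 2-bromo-3,5-dimethoxyphenol
Conditions: NBS, i-Pr2NH (10 mol%), CH2Cl2, 0 °C
Reagents that add atoms: N-bromosuccinimide, O=C1CCC(=O)N1Br
Why: amine-mediated electrophilic bromination with NBS is ortho-selective for phenols, the two ortho positions of 9 are equivalent, and the para position is flanked by two methoxy groups.

Step 6
Reactants: 10 2-bromo-3,5-dimethoxyphenol; 11 2-bromo-1,1-diethoxyethane
Product: 12 2-bromo-1-(2,2-diethoxyethoxy)-3,5-dimethoxybenzene
Conditions: K2CO3, DMF, 110 °C
Reagents that add atoms: none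
Why: Williamson ether synthesis of the phenoxide with the primary bromide of 11 should proceed cleanly because the acetal is stable to base.

Step 7
Reactants: 12 2-bromo-1-(2,2-diethoxyethoxy)-3,5-dimethoxybenzene
Product: 14 7-bromo-4,6-dimethoxy-1-benzofuran, via 3-ethoxy-2,3-dihydrobenzofuran 13 (not isolated)
Conditions: polyphosphoric acid, PhCl, 110 °C
Reagents that add atoms: none
Why: acid-catalysed cyclodehydration: the oxocarbenium ion from the acetal alkylates the only free position ortho to the ether oxygen (intramolecular Friedel–Crafts reaction, activated by both methoxy groups) to give 13, and loss of ethanol forms the furan ring.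

Step 8
Reactants: 14 7-bromo-4,6-dimethoxy-1-benzofuran; 8 (6S)-N-methoxy-N,3-dimethyl-6-phenylcyclohexa-1,3-diene-1-carboxamide
Product: 16 (4,6-dimethoxy-1-benzofuran-7-yl)[(6S)-3-methyl-6-phenylcyclohexa-1,3-dien-1-yl]methanone, via aryllithium 15 (not isolated)
Conditions: n-BuLi, THF, −78 °C; then 8, −78 to 0 °C; aq. NH4Cl
Reagents that add atoms: none
Why: bromine–lithium exchange at −78 °C is faster than deprotonation at the furan C2 position, and addition of 15 to the N-methoxy-N-methylamide should stop at the ketone stage because the carbonyl group is set free only on work-up.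

Step 9
Reactants: 16 (4,6-dimethoxy-1-benzofuran-7-yl)[(6S)-3-methyl-6-phenylcyclohexa-1,3-dien-1-yl]methanone; 17 (3-methylbut-2-en-1-yl)magnesium chloride
Product: 18 1-(4,6-dimethoxy-1-benzofuran-7-yl)-2,2-dimethyl-1-[(6S)-3-methyl-6-phenylcyclohexa-1,3-dien-1-yl]but-3-en-1-ol (both epimers at the carbinol carbon)
Conditions: THF, −78 °C; cold aq. NH4Cl
Reagents that add atoms: none
Why: allylic Grignard reagents add 1,2 even to hindered conjugated ketones through a six-membered transition state with allylic transposition, so the tertiary 1,1-dimethylallyl carbinol should form; its new carbinol stereocenter is unselective and is lost in step 10.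

Step 10
Reactants: 18 1-(4,6-dimethoxy-1-benzofuran-7-yl)-2,2-dimethyl-1-[(6S)-3-methyl-6-phenylcyclohexa-1,3-dien-1-yl]but-3-en-1-ol
Product: 21 (4,6-dimethoxy-1-benzofuran-7-yl)[(1R,2S,6R)-3-methyl-2-(3-methylbut-2-en-1-yl)-6-phenylcyclohex-3-en-1-yl]methanone, via potassium alkoxide 19 (not isolated), via potassium enolate 20 (not isolated)
Conditions: KH, 18-crown-6, THF, 0 °C to rt; then AcOH, −78 °C
Reagents that add atoms: none
Why: anionic oxy-Cope rearrangement: in alkoxide 19 the CH2 terminus of the dimethylallyl group should bond to C2 through a chair transition state on the face opposite the pseudoaxial C6 phenyl group (sets C2, prenyl trans to phenyl) and give enolate 20, whose protonation at −78 °C on the face away from the axial C2 prenyl group should set C1 with the acyl group cis to prenyl and trans to phenyl.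

Step 11
Reactants: 21 (4,6-dimethoxy-1-benzofuran-7-yl)[(1R,2S,6R)-3-methyl-2-(3-methylbut-2-en-1-yl)-6-phenylcyclohex-3-en-1-yl]methanone
Product: 22 (6-hydroxy-4-methoxy-1-benzofuran-7-yl)[(1R,2S,6R)-3-methyl-2-(3-methylbut-2-en-1-yl)-6-phenylcyclohex-3-en-1-yl]methanone
Conditions: BCl3, CH2Cl2, −78 to −20 °C; then aq. NaHCO3
Reagents that add atoms: none
Why: BCl3 binds the ketone oxygen and the neighbouring 6-methoxy oxygen of the benzofuran and should cleave only that methyl ether (chelation-controlled ortho-demethylation), leaving the 4-methoxy group, the alkenes and the three stereocenters untouched at low temperature.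

Compound list
1 | ethyl (2E)-pent-2-enoate | CCOC(=O)/C=C/CC | starting material
2 | ethyl (2E)-4-bromopent-2-enoate (racemic) | CCOC(=O)/C=C/C(C)Br | intermediate
3 | [(3E)-5-ethoxy-5-oxopent-3-en-2-yl]triphenylphosphonium bromide (racemic) | CCOC(=O)/C=C/C(C)[P+](c1ccccc1)(c1ccccc1)c1ccccc1.[Br-] | intermediate
4 | (2E)-3-phenylprop-2-enal (cinnamaldehyde) | O=C/C=C/c1ccccc1 | starting material
5 | ethyl (2E)-4-(triphenyl-λ5-phosphanylidene)pent-2-enoate | CCOC(=O)/C=C/C(C)=P(c1ccccc1)(c1ccccc1)c1ccccc1 | intermediate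
6 | ethyl 2-[(1S)-3-oxo-1-phenylpropyl]-4-(triphenyl-λ5-phosphanylidene)pent-2-enoate | CCOC(=O)C(=CC(C)=P(c1ccccc1)(c1ccccc1)c1ccccc1)[C@@H](CC=O)c1ccccc1 | intermediate
7 | ethyl (6S)-3-methyl-6-phenylcyclohexa-1,3-diene-1-carboxylate | CCOC(=O)C1=CC(C)=CC[C@H]1c1ccccc1 | intermediate
8 | (6S)-N-methoxy-N,3-dimethyl-6-phenylcyclohexa-1,3-diene-1-carboxamide | CON(C)C(=O)C1=CC(C)=CC[C@H]1c1ccccc1 | intermediate
9 | 3,5-dimethoxyphenol | COc1cc(O)cc(OC)c1 | starting material
10 | 2-bromo-3,5-dimethoxyphenol | COc1cc(O)c(Br)c(OC)c1 | intermediate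
11 | 2-bromo-1,1-diethoxyethane | CCOC(CBr)OCC | starting material
12 | 2-bromo-1-(2,2-diethoxyethoxy)-3,5-dimethoxybenzene | CCOC(COc1cc(OC)cc(OC)c1Br)OCC | intermediate
13 | 7-bromo-3-ethoxy-4,6-dimethoxy-2,3-dihydro-1-benzofuran (racemic) | CCOC1COc2c(Br)c(OC)cc(OC)c12 | intermediate
14 | 7-bromo-4,6-dimethoxy-1-benzofuran | COc1cc(OC)c(Br)c2occc12 | intermediate
15 | (4,6-dimethoxy-1-benzofuran-7-yl)lithium | COc1cc(OC)c([Li])c2occc12 | intermediate
16 | (4,6-dimethoxy-1-benzofuran-7-yl)[(6S)-3-methyl-6-phenylcyclohexa-1,3-dien-1-yl]methanone | COc1cc(OC)c(C(=O)C2=CC(C)=CC[C@H]2c2ccccc2)c2occc12 | intermediate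
17 | (3-methylbut-2-en-1-yl)magnesium chloride (prenylmagnesium chloride) | CC(C)=CC[Mg]Cl | starting material
18 | 1-(4,6-dimethoxy-1-benzofuran-7-yl)-2,2-dimethyl-1-[(6S)-3-methyl-6-phenylcyclohexa-1,3-dien-1-yl]but-3-en-1-ol (both carbinol epimers) | COc1cc(OC)c(C(O)(C(C)(C)C=C)C2=CC(C)=CC[C@H]2c2ccccc2)c2occc12 | intermediate
19 | potassium alkoxide of 18 | COc1cc(OC)c(C([O-])(C(C)(C)C=C)C2=CC(C)=CC[C@H]2c2ccccc2)c2occc12.[K+] | intermediate
20 | potassium enolate of 21 (exocyclic enolate at C1, C2 and C6 configured as in 21) | COc1cc(OC)c(C([O-])=C2[C@H](CC=C(C)C)C(C)=CC[C@H]2c2ccccc2)c2occc12.[K+] | intermediate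
21 | (4,6-dimethoxy-1-benzofuran-7-yl)[(1R,2S,6R)-3-methyl-2-(3-methylbut-2-en-1-yl)-6-phenylcyclohex-3-en-1-yl]methanone | COc1cc(OC)c(C(=O)[C@@H]2[C@H](CC=C(C)C)C(C)=CC[C@H]2c2ccccc2)c2occc12 | intermediate
22 | (6-hydroxy-4-methoxy-1-benzofuran-7-yl)[(1R,2S,6R)-3-methyl-2-(3-methylbut-2-en-1-yl)-6-phenylcyclohex-3-en-1-yl]methanone | COc1cc(O)c(C(=O)[C@@H]2[C@H](CC=C(C)C)C(C)=CC[C@H]2c2ccccc2)c2occc12 | target

Total step count: 11 steps.
Longest linear sequence: 8 steps (steps 1, 2, 3, 4, 8, 9, 10, 11); the aryl branch (steps 5–7) joins at step 8.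

Steps most likely to fail

Step 3. Direct olefination of the free aldehyde by ylide 5, or base-promoted addition outside the iminium cycle, would divert material from ring formation and erode the enantiofacial control. The fallback sets out from 4 and comes back at 7. Amine-catalysed Michael addition of ethyl 3-oxopentanoate to 4 (same pyrrolidine catalyst, PhCO2H, toluene), followed by acid-promoted intramolecular aldol condensation (TsOH, toluene, 60 °C), should give ethyl (6R)-3-methyl-2-oxo-6-phenylcyclohex-3-ene-1-carboxylate F1 (C1 as keto/enol mixture). Enol triflate formation (NaH, PhNTf2, THF) should give ethyl (6S)-3-methyl-6-phenyl-2-{[(trifluoromethyl)sulfonyl]oxy}cyclohexa-1,3-diene-1-carboxylate F2. Reduction with Pd(OAc)2, PPh3, HCO2H and Bu3N in DMF at 60 °C should then return 7.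

Step 10. The crowded tertiary alkoxide may fragment by loss of the allyl unit before it rearranges, and the shift or the enolate protonation may occur with poor facial selectivity. The fallback sets out from 8 and comes back at 21, moving the rearrangement to the aldehyde oxidation level, where the carbinol is secondary and far less crowded. DIBAL-H (THF, −78 °C) should reduce 8 to (6S)-3-methyl-6-phenylcyclohexa-1,3-diene-1-carbaldehyde F3. Addition of 17 should give 2,2-dimethyl-1-[(6S)-3-methyl-6-phenylcyclohexa-1,3-dien-1-yl]but-3-en-1-ol F4. Its potassium alkoxide (KH, 18-crown-6, THF; AcOH quench at −78 °C) should rearrange to (1R,2S,6R)-3-methyl-2-(3-methylbut-2-en-1-yl)-6-phenylcyclohex-3-ene-1-carbaldehyde F5. Addition of aryllithium 15 should give (4,6-dimethoxy-1-benzofuran-7-yl)[(1R,2S,6R)-3-methyl-2-(3-methylbut-2-en-1-yl)-6-phenylcyclohex-3-en-1-yl]methanol F6, and oxidation with DMP (CH2Cl2, NaHCO3) should return 21.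

Step 11. Ether cleavage under Lewis acid may be accompanied by epimerisation at C1 through a boron enolate, or by HCl addition to the trisubstituted alkenes. The fallback sets out from 16 and comes back at 22, removing the methyl group before the prenyl group and the C1 stereocenter exist. BCl3 (CH2Cl2, −78 °C) should convert 16 into (6-hydroxy-4-methoxy-1-benzofuran-7-yl)[(6S)-3-methyl-6-phenylcyclohexa-1,3-dien-1-yl]methanone F7. Protection with MOMCl and i-Pr2NEt should give [4-methoxy-6-(methoxymethoxy)-1-benzofuran-7-yl][(6S)-3-methyl-6-phenylcyclohexa-1,3-dien-1-yl]methanone F8, which keeps the phenol masked so that the later carbinol cannot ionise towards an ortho-quinone methide. Addition of 17 should give 1-[4-methoxy-6-(methoxymethoxy)-1-benzofuran-7-yl]-2,2-dimethyl-1-[(6S)-3-methyl-6-phenylcyclohexa-1,3-dien-1-yl]but-3-en-1-ol F9. Rearrangement (KH, 18-crown-6, THF; AcOH at −78 °C) should give [4-methoxy-6-(methoxymethoxy)-1-benzofuran-7-yl][(1R,2S,6R)-3-methyl-2-(3-methylbut-2-en-1-yl)-6-phenylcyclohex-3-en-1-yl]methanone F10, and mild acetal cleavage (HCl, MeOH, rt) should give 22.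

Further compounds
F1 | step 3 | ethyl (6R)-3-methyl-2-oxo-6-phenylcyclohex-3-ene-1-carboxylate | CCOC(=O)C1C(=O)C(C)=CC[C@H]1c1ccccc1
F2 | step 3 | ethyl (6S)-3-methyl-6-phenyl-2-{[(trifluoromethyl)sulfonyl]oxy}cyclohexa-1,3-diene-1-carboxylate | CCOC(=O)C1=C(OS(=O)(=O)C(F)(F)F)C(C)=CC[C@H]1c1ccccc1
F3 | step 10 | (6S)-3-methyl-6-phenylcyclohexa-1,3-diene-1-carbaldehyde | O=CC1=CC(C)=CC[C@H]1c1ccccc1
F4 | step 10 | 2,2-dimethyl-1-[(6S)-3-methyl-6-phenylcyclohexa-1,3-dien-1-yl]but-3-en-1-ol | OC(C(C)(C)C=C)C1=CC(C)=CC[C@H]1c1ccccc1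
F5 | step 10 | (1R,2S,6R)-3-methyl-2-(3-methylbut-2-en-1-yl)-6-phenylcyclohex-3-ene-1-carbaldehyde | O=C[C@@H]1[C@H](CC=C(C)C)C(C)=CC[C@H]1c1ccccc1
F6 | step 10 | (4,6-dimethoxy-1-benzofuran-7-yl)[(1R,2S,6R)-3-methyl-2-(3-methylbut-2-en-1-yl)-6-phenylcyclohex-3-en-1-yl]methanol | COc1cc(OC)c(C(O)[C@@H]2[C@H](CC=C(C)C)C(C)=CC[C@H]2c2ccccc2)c2occc12
F7 | step 11 | (6-hydroxy-4-methoxy-1-benzofuran-7-yl)[(6S)-3-methyl-6-phenylcyclohexa-1,3-dien-1-yl]methanone | COc1cc(O)c(C(=O)C2=CC(C)=CC[C@H]2c2ccccc2)c2occc12
F8 | step 11 | [4-methoxy-6-(methoxymethoxy)-1-benzofuran-7-yl][(6S)-3-methyl-6-phenylcyclohexa-1,3-dien-1-yl]methanone | COc1cc(OCOC)c(C(=O)C2=CC(C)=CC[C@H]2c2ccccc2)c2occc12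
F9 | step 11 | 1-[4-methoxy-6-(methoxymethoxy)-1-benzofuran-7-yl]-2,2-dimethyl-1-[(6S)-3-methyl-6-phenylcyclohexa-1,3-dien-1-yl]but-3-en-1-ol | COc1cc(OCOC)c(C(O)(C(C)(C)C=C)C2=CC(C)=CC[C@H]2c2ccccc2)c2occc12
F10 | step 11 | [4-methoxy-6-(methoxymethoxy)-1-benzofuran-7-yl][(1R,2S,6R)-3-methyl-2-(3-methylbut-2-en-1-yl)-6-phenylcyclohex-3-en-1-yl]methanone | COc1cc(OCOC)c(C(=O)[C@@H]2[C@H](CC=C(C)C)C(C)=CC[C@H]2c2ccccc2)c2occc12
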